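**Retrosynthetic overview**

1. Numbering (spiro[4.5]decane): C1 = CH–O(isobutyryl), C2 = CH2, C3 = CH(isopropenyl), C4 = CH2, C5 = spiro carbon, C6 = C(CH3)=, C7 = =CH, C8 = C=O, C9 = CH–OAc, C10 = CH(CH3). Ring A is the cyclopentane, ring B the cyclohexenone.
2. Late stage: C9–OAc by α′-acetoxylation, the C1 ester by acylation, C6=C7 by Saegusa–Ito oxidation of a silyl enol ether, and the C3 isopropenyl group by hydroboration/Zweifel olefination of a C3=C4 alkene, which is what remains of a temporary C4 ketone.
3. Key disconnection: C5–C6 and C9–C10 in one formal [4+2] annulation between (E)-2-silyloxypenta-1,3-diene and an (E)-2-ethylidenecyclopentanone. Ring A is bought as a silyloxycyclopentenone; ring B is formed in the key step.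
4. Enabling feature: in ring A the spiro carbon C5 lies between the CH2 carbon C4 and the oxygenated C1. With C4 at the ketone level, C5=C10 becomes the α,β-bond of an exocyclic enone of matched polarity, and the C1–O stereocentre (the only one bought) sits on the allylic carbon and directs the face. In ring B the C8 oxygen is 1,4 and the C6 methyl 1,2 to C5, which is the substitution pattern of the diene.
5. The dienophile comes from the bought cyclopentenone by aldol addition of acetaldehyde, hydrogenation and dehydration.

Key step: step 5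

Remark: the carbinol centre made in step 2 and the C6 centre made in step 5 form without control and are removed in steps 4 and 10, so they are left unassigned in the SMILES; commercial solutions of LiN(iPr)2 and KN(SiMe3)2 are assumed.

**Route**

Step 1
Reactants: 1 (E)-pent-3-en-2-one
Product: 2 (E)-tert-butyldimethyl(penta-1,3-dien-2-yloxy)silane
Conditions: TBSOTf, Et3N, Et2O, 0 °C
Reagents that add atoms: tert-butyldimethylsilyl trifluoromethanesulfonate, CC(C)(C)[Si](C)(C)OS(=O)(=O)C(F)(F)F
Why: Soft enolisation of the methyl ketone (silyl triflate/amine enol silylation) should remove a methyl proton and give the cross-conjugated 2-silyloxydiene with the (E)-propenyl unit unchanged.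

Step 2
Reactants: 3 (S)-4-(tert-butyldimethylsilyloxy)cyclopent-2-en-1-one
Product: 5 trans-4-(tert-butyldimethylsilyloxy)-5-(1-hydroxyethyl)cyclopent-2-en-1-one (carbinol epimers), via lithium enolate 4 (not isolated)
Conditions: LiN(iPr)2, THF, −78 °C; CH3CHO, −78 °C; AcOH quench
Reagents that add atoms: acetaldehyde, CC=O
Why: Kinetic deprotonation at the only sp3 α-carbon followed by a directed aldol addition should give the β-hydroxy ketone, the aldehyde entering trans to the silyloxy group, and β-elimination from the enolate is disfavoured because it would have to form cyclopentadienone.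

Step 3
Reactants: 5 trans-4-(tert-butyldimethylsilyloxy)-5-(1-hydroxyethyl)cyclopent-2-en-1-one
Product: 6 trans-3-(tert-butyldimethylsilyloxy)-2-(1-hydroxyethyl)cyclopentan-1-one (carbinol epimers)
Conditions: H2 (1 atm), Pd/C, EtOAc, rt
Reagents that add atoms: none
Why: Catalytic hydrogenation should saturate the ring enone C=C bond while it is the only alkene present, so no choice between two enone double bonds is needed later.

Step 4
Reactants: 6 trans-3-(tert-butyldimethylsilyloxy)-2-(1-hydroxyethyl)cyclopentan-1-one
Product: 8 (R,E)-3-(tert-butyldimethylsilyloxy)-2-ethylidenecyclopentan-1-one, via mesylate 7 (not isolated)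
Conditions: MsCl, Et3N, CH2Cl2, 0 °C to rt
Reagents that add atoms: none
Why: Mesylation and E1cB elimination (aldol dehydration) should give the exocyclic enone as the favoured (E)-isomer with the methyl group anti to the carbonyl, because mesylate leaves far more readily than the silyloxy group on the other β-carbon.

Step 5
Reactants: 8 (R,E)-3-(tert-butyldimethylsilyloxy)-2-ethylidenecyclopentan-1-one, 2 (E)-tert-butyldimethyl(penta-1,3-dien-2-yloxy)silane
Product: 10 1,8-bis(tert-butyldimethylsilyloxy)-6,10-dimethylspiro[4.5]dec-7-en-4-one (C1/C5/C10 as in the target; C6 unassigned), via silyl-transfer Michael adduct 9 (not isolated)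
Conditions: Tf2NH (5 mol%), CH2Cl2, −78 to −40 °C; Et3N quench
Reagents that add atoms: none
Why: Tf2NH is silylated by 2 to TBSNTf2, which activates the enone of 8; the CH2 terminus of the diene (C9) adds to the β-carbon C10 with silyl transfer to the C4 oxygen (Mukaiyama–Michael addition, giving 9), and the ring A silyl enol ether then adds through C5 to the β-carbon C6 of the released enone while the silyl group returns to O8, so the net change is a formal [4+2] cycloaddition that forms C9–C10 and C5–C6 and leaves the C8 oxygen as a regiodefined silyl enol ether. The closest known reaction type is the triflimide-catalysed Diels–Alder reaction (double Mukaiyama–Michael annulation) of 2-silyloxydienes with hindered enones that builds quaternary ring carbons. Ring B is closed by a 6-endo-trig Michael addition in which both carbons of the acceptor bond C6=C7 lie in the new ring (in the concerted limit, a [4+2] closure with the diene s-cis). C5 is controlled by the C1 stereocentre: allylic 1,3-strain between the (E)-methyl group and C1 holds C1–H in the enone plane and the silyloxy group perpendicular to it, so both bonds form on the face anti to that group and C6 ends trans to the C1 oxygen; C10 follows from the (E)-geometry, since C9 and C6 arrive on the same face without rotation about C5–C10 (rotation in 9 is opposed by allylic strain with the C4 silyloxy group), which leaves the C10 methyl syn to C1; C6 forms without control and is erased in step 10. The step needs regioselectivity (C9 to C10, C6 to C5), secured by pairing the most nucleophilic diene terminus with the enone β-carbon; 1,4- rather than 1,2-addition, secured by the hindered C4 carbonyl; and π-facial selectivity, secured by the C1 silyloxy group.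

Step 6
Reactants: 10 1,8-bis(tert-butyldimethylsilyloxy)-6,10-dimethylspiro[4.5]dec-7-en-4-one
Product: 12 1,8-bis(tert-butyldimethylsilyloxy)-6,10-dimethylspiro[4.5]deca-3,7-dien-4-yl trifluoromethanesulfonate, via potassium enolate 11 (not isolated)
Conditions: KN(SiMe3)2, THF, −78 °C; PhNTf2, −78 to 0 °C
Reagents that add atoms: N-phenylbis(trifluoromethanesulfonimide), O=S(=O)(N(c1ccccc1)S(=O)(=O)C(F)(F)F)C(F)(F)F
Why: Deprotonation can occur only at C3 (C5 is quaternary and the ring B carbonyl is masked as its silyl enol ether), and O-triflation of the enolate (enol triflate formation) should give the C3=C4 enol triflate.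

Step 7
Reactants: 12 1,8-bis(tert-butyldimethylsilyloxy)-6,10-dimethylspiro[4.5]deca-3,7-dien-4-yl trifluoromethanesulfonate
Product: 13 1,8-bis(tert-butyldimethylsilyloxy)-6,10-dimethylspiro[4.5]deca-3,7-diene
Conditions: Pd(OAc)2 (5 mol%), PPh3, HCO2H, Et3N, DMF, 60 °C
Reagents that add atoms: none
Why: Palladium-catalysed formate reduction of the enol triflate (oxidative addition, formate decarboxylation, reductive elimination) should replace OTf by H, so the former activating carbonyl carbon C4 becomes an olefinic CH while the silyl enol ether survives the buffered medium.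

Step 8
Reactants: 13 1,8-bis(tert-butyldimethylsilyloxy)-6,10-dimethylspiro[4.5]deca-3,7-diene
Product: 14 2-[1,8-bis(tert-butyldimethylsilyloxy)-6,10-dimethylspiro[4.5]dec-7-en-3-yl]-4,4,5,5-tetramethyl-1,3,2-dioxaborolane (boron trans to the C1 oxygen)
Conditions: HBpin, [Ir(cod)Cl]2 (1.5 mol%), dppe (3 mol%), CH2Cl2, rt
Reagents that add atoms: pinacolborane, CC1(C)OBOC1(C)C
Why: Iridium-catalysed hydroboration of the cis-disubstituted ring A alkene should place boron on C3, remote from the quaternary C5, and on the face anti to the C1 silyloxy group as in hydroboration of 4-substituted cyclopentenes, which sets C3, while the hindered trisubstituted silyl enol ether should not compete.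

Step 9
Reactants: 14 2-[1,8-bis(tert-butyldimethylsilyloxy)-6,10-dimethylspiro[4.5]dec-7-en-3-yl]-4,4,5,5-tetramethyl-1,3,2-dioxaborolane
Product: 17 1,8-bis(tert-butyldimethylsilyloxy)-6,10-dimethyl-3-(prop-1-en-2-yl)spiro[4.5]dec-7-ene, via boronate complex 15 (not isolated), via iodoboronate 16 (not isolated)
Conditions: 2-bromopropene, t-BuLi, THF, −78 °C; add 14; I2, MeOH, −78 °C; NaOMe, −78 °C to rt
Reagents that add atoms: isopropenyllithium C=C(C)[Li] (made in the flask from 2-bromopropene C=C(C)Br)
Why: In the Zweifel olefination the alkenyllithium adds to boron, iodine triggers 1,2-migration of the C3 alkyl group with retention of configuration, and methoxide-induced elimination of the β-iodoboronate releases the 1,1-disubstituted alkene, so the isopropenyl group takes the place of boron trans to the C1 oxygen.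

Step 10
Reactants: 17 1,8-bis(tert-butyldimethylsilyloxy)-6,10-dimethyl-3-(prop-1-en-2-yl)spiro[4.5]dec-7-ene
Product: 19 1-(tert-butyldimethylsilyloxy)-6,10-dimethyl-3-(prop-1-en-2-yl)spiro[4.5]dec-6-en-8-one, via palladium enolate 18 (not isolated)
Conditions: Pd(OAc)2 (1.1 equiv), MeCN, rt
Reagents that add atoms: none
Why: In the Saegusa–Ito oxidation the silyl enol ether is converted to a C7 palladium enolate and β-hydride elimination of the C6 hydrogen should give the C6=C7 enone regiospecifically and remove the uncontrolled C6 centre.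

Step 11
Reactants: 19 1-(tert-butyldimethylsilyloxy)-6,10-dimethyl-3-(prop-1-en-2-yl)spiro[4.5]dec-6-en-8-one
Product: 20 1-hydroxy-6,10-dimethyl-3-(prop-1-en-2-yl)spiro[4.5]dec-6-en-8-one
Conditions: HF·pyridine, THF, 0 °C to rt
Reagents that add atoms: none
Why: Fluoride-mediated cleavage of the secondary silyl ether under weakly acidic conditions should free the C1 alcohol without affecting the enone or the isopropenyl group.

Step 12
Reactants: 20 1-hydroxy-6,10-dimethyl-3-(prop-1-en-2-yl)spiro[4.5]dec-6-en-8-one
Product: 21 6,10-dimethyl-8-oxo-3-(prop-1-en-2-yl)spiro[4.5]dec-6-en-1-yl 2-methylpropanoate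
Conditions: isobutyryl chloride, pyridine, DMAP (cat.), CH2Cl2, 0 °C to rt
Reagents that add atoms: isobutyryl chloride, CC(C)C(=O)Cl
Why: DMAP-catalysed acylation (nucleophilic catalysis) of the hindered secondary alcohol should give the isobutyrate with retention at C1.

Step 13
Reactants: 21 6,10-dimethyl-8-oxo-3-(prop-1-en-2-yl)spiro[4.5]dec-6-en-1-yl 2-methylpropanoate
Product: 22 (1R,3S,5R,9R,10S)-9-acetoxy-6,10-dimethyl-8-oxo-3-(prop-1-en-2-yl)spiro[4.5]dec-6-en-1-yl 2-methylpropanoate (target)
Conditions: Mn(OAc)3·2H2O (4 equiv), benzene, reflux (water separator)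
Reagents that add atoms: manganese triacetate, CC(=O)[O-].CC(=O)[O-].CC(=O)[O-].[Mn+3]
Why: α′-Acetoxylation of the enone with manganese triacetate (manganese enolate, α′-keto radical, acetate transfer) should occur at C9, the only sp3 α-carbon, and place the acetate trans to the neighbouring C10 methyl group, which is the less hindered approach and the equatorial, thermodynamically preferred arrangement.

**Compound list**

1 | (E)-pent-3-en-2-one | C/C=C/C(C)=O | starting material
2 | (E)-tert-butyldimethyl(penta-1,3-dien-2-yloxy)silane | C=C(O[Si](C)(C)C(C)(C)C)/C=C/C | intermediate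
3 | (S)-4-(tert-butyldimethylsilyloxy)cyclopent-2-en-1-one | O=C1C[C@H](O[Si](C)(C)C(C)(C)C)C=C1 | starting material
4 | lithium enolate of 3 (cross-conjugated dienolate) | [Li]OC1=C[C@H](O[Si](C)(C)C(C)(C)C)C=C1 | intermediate
5 | trans-4-(tert-butyldimethylsilyloxy)-5-(1-hydroxyethyl)cyclopent-2-en-1-one (carbinol epimers) | CC(O)[C@H]1[C@H](O[Si](C)(C)C(C)(C)C)C=CC1=O | intermediate
6 | trans-3-(tert-butyldimethylsilyloxy)-2-(1-hydroxyethyl)cyclopentan-1-one (carbinol epimers) | CC(O)[C@H]1[C@H](O[Si](C)(C)C(C)(C)C)CCC1=O | intermediate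
7 | methanesulfonate of 6 | CC(OS(C)(=O)=O)[C@H]1[C@H](O[Si](C)(C)C(C)(C)C)CCC1=O | intermediate
8 | (R,E)-3-(tert-butyldimethylsilyloxy)-2-ethylidenecyclopentan-1-one | C/C=C1/C(=O)CC[C@H]1O[Si](C)(C)C(C)(C)C | intermediate
9 | silyl-transfer Michael adduct: ring A C4 silyl enol ether carrying the (E)-5-oxohept-5-en... side chain 1-methyl-3-oxohex-4-enyl at C5 (C1 and C10 as in the target) | C/C=C/C(=O)C[C@@H](C)C1=C(O[Si](C)(C)C(C)(C)C)CC[C@H]1O[Si](C)(C)C(C)(C)C | intermediate
10 | 1,8-bis(tert-butyldimethylsilyloxy)-6,10-dimethylspiro[4.5]dec-7-en-4-one (C6 trans to the C1 oxygen; C10 methyl syn to C1; C6 unassigned) | C1C[C@@H](O[Si](C)(C)C(C)(C)C)[C@@]2(C1=O)C(C)C=C(O[Si](C)(C)C(C)(C)C)C[C@H]2C | intermediate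
11 | potassium C3=C4 enolate of 10 | [K]OC1=CC[C@@H](O[Si](C)(C)C(C)(C)C)[C@]12C(C)C=C(O[Si](C)(C)C(C)(C)C)C[C@H]2C | intermediate
12 | 1,8-bis(tert-butyldimethylsilyloxy)-6,10-dimethylspiro[4.5]deca-3,7-dien-4-yl trifluoromethanesulfonate | FC(F)(F)S(=O)(=O)OC1=CC[C@@H](O[Si](C)(C)C(C)(C)C)[C@]12C(C)C=C(O[Si](C)(C)C(C)(C)C)C[C@H]2C | intermediate
13 | 1,8-bis(tert-butyldimethylsilyloxy)-6,10-dimethylspiro[4.5]deca-3,7-diene | C1=CC[C@@H](O[Si](C)(C)C(C)(C)C)[C@]12C(C)C=C(O[Si](C)(C)C(C)(C)C)C[C@H]2C | intermediate
14 | C3 pinacol boronate of the spiro bis-silyl ether (boron trans to the C1 oxygen) | CC1(C)OB(OC1(C)C)[C@@H]2C[C@@H](O[Si](C)(C)C(C)(C)C)[C@@]3(C2)C(C)C=C(O[Si](C)(C)C(C)(C)C)C[C@H]3C | intermediate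
15 | lithium isopropenyl boronate complex of 14 | [Li+].CC1(C)O[B-](OC1(C)C)(C(C)=C)[C@@H]2C[C@@H](O[Si](C)(C)C(C)(C)C)[C@@]3(C2)C(C)C=C(O[Si](C)(C)C(C)(C)C)C[C@H]3C | intermediate
16 | β-iodoboronate after 1,2-migration (C3–C(CH3)(Bpin)–CH2I; new carbon unassigned) | CC1(C)OB(OC1(C)C)C(C)(CI)[C@@H]2C[C@@H](O[Si](C)(C)C(C)(C)C)[C@@]3(C2)C(C)C=C(O[Si](C)(C)C(C)(C)C)C[C@H]3C | intermediate
17 | 1,8-bis(tert-butyldimethylsilyloxy)-6,10-dimethyl-3-(prop-1-en-2-yl)spiro[4.5]dec-7-ene (isopropenyl trans to the C1 oxygen) | C=C(C)[C@@H]1C[C@@H](O[Si](C)(C)C(C)(C)C)[C@@]2(C1)C(C)C=C(O[Si](C)(C)C(C)(C)C)C[C@H]2C | intermediate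
18 | C7 acetoxypalladium enolate derived from 17 | C=C(C)[C@@H]1C[C@@H](O[Si](C)(C)C(C)(C)C)[C@@]2(C1)C(C)C([Pd]OC(C)=O)C(=O)C[C@H]2C | intermediate
19 | 1-(tert-butyldimethylsilyloxy)-6,10-dimethyl-3-(prop-1-en-2-yl)spiro[4.5]dec-6-en-8-one | C=C(C)[C@@H]1C[C@@H](O[Si](C)(C)C(C)(C)C)[C@@]2(C1)C(C)=CC(=O)C[C@H]2C | intermediate
20 | 1-hydroxy-6,10-dimethyl-3-(prop-1-en-2-yl)spiro[4.5]dec-6-en-8-one | C=C(C)[C@@H]1C[C@@H](O)[C@@]2(C1)C(C)=CC(=O)C[C@H]2C | intermediate
21 | 6,10-dimethyl-8-oxo-3-(prop-1-en-2-yl)spiro[4.5]dec-6-en-1-yl 2-methylpropanoate | C=C(C)[C@@H]1C[C@@H](OC(=O)C(C)C)[C@@]2(C1)C(C)=CC(=O)C[C@H]2C | intermediate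
22 | (1R,3S,5R,9R,10S)-9-acetoxy-6,10-dimethyl-8-oxo-3-(prop-1-en-2-yl)spiro[4.5]dec-6-en-1-yl 2-methylpropanoate | C=C(C)[C@@H]1C[C@@H](OC(=O)C(C)C)[C@@]2(C1)C(C)=CC(=O)[C@H](OC(C)=O)[C@H]2C | target

**Step count and risks**

Total step count: 13. Longest linear sequence: 12 steps (from 3 to 22, steps 2–13); step 1 prepares the diene.

Steps most likely to fail:

Step 5 (key step). The acid-catalysed sequence may stall after the first conjugate addition, because the C5–C6 bond joins a fully substituted carbon to a secondary one. The silyl Lewis acid may also ionise the allylic C1 silyl ether, which would remove the directing group. The fallback sets out from 1 and 8 and returns at 10 by an anionic double Michael annulation. Kinetic deprotonation of 1 at its methyl group (LiN(iPr)2, THF, −78 °C) would give lithium (E)-penta-1,3-dien-2-olate F1. Addition of 8 would form C9–C10 anti to the silyloxy group and give the conjugate-adduct lithium enolate F2. On warming to −40 °C, F2 would close onto the side-chain enone (C5–C6) to give the C8 lithium enolate of the spiro diketone F3. O-silylation of F3 with TBSCl/HMPA would return the route to 10 with the same enol ether regiochemistry.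

Step 8. Boron may be delivered with poor facial selectivity, giving the C3 epimer, or the silyl enol ether may be hydroborated as well. The fallback sets out from 13 and returns at 17, bypassing 14 and step 9, by a reductive Heck reaction (2-bromopropene, Pd(OAc)2, PPh3, HCO2Na, Bu4NCl, DMF, 60 °C, sealed tube). Syn-carbopalladation should place the isopropenyl group on the less hindered C3, on the face away from the silyloxy group. The resulting C4–palladium bond has no syn β-hydrogen (C5 is quaternary and the C3 hydrogen is anti), so it should be reduced by formate. This fallback forms no new isolable compound (F0).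

Step 13. The radical acetoxylation may show low diastereoselectivity at C9, or side reactions may occur at the isopropenyl group under the oxidative conditions. The fallback sets out from 21 and returns at 22 by enolate oxidation. LiN(SiMe3)2 (THF, −78 °C) should deprotonate 21 at C9 to the cross-conjugated lithium dienolate F4. 2-(Phenylsulfonyl)-3-phenyloxaziridine should hydroxylate it anti to the C10 methyl group and, after an AcOH quench, give the 9-hydroxy enone F5. Acetylation of F5 (Ac2O, DMAP, pyridine, CH2Cl2) would give 22.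

Further compounds

F1 | step 5 | lithium (E)-penta-1,3-dien-2-olate | [Li]OC(=C)/C=C/C
F2 | step 5 | conjugate-adduct lithium enolate (ring A C4 enolate with the enone side chain at C5) | C/C=C/C(=O)C[C@@H](C)C1=C(O[Li])CC[C@H]1O[Si](C)(C)C(C)(C)C
F3 | step 5 | C8 lithium enolate of 1-(tert-butyldimethylsilyloxy)-6,10-dimethylspiro[4.5]decane-4,8-dione | C1C[C@@H](O[Si](C)(C)C(C)(C)C)[C@@]2(C1=O)C(C)C=C(O[Li])C[C@H]2C
F0 | step 8 | none | none
F4 | step 13 | cross-conjugated lithium dienolate of 21 | C=C(C)[C@@H]1C[C@@H](OC(=O)C(C)C)[C@@]2(C1)C(C)=CC(O[Li])=C[C@H]2C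
F5 | step 13 | 9-hydroxy-6,10-dimethyl-8-oxo-3-(prop-1-en-2-yl)spiro[4.5]dec-6-en-1-yl 2-methylpropanoate (hydroxyl trans to the C10 methyl) | C=C(C)[C@@H]1C[C@@H](OC(=O)C(C)C)[C@@]2(C1)C(C)=CC(=O)[C@H](O)[C@H]2C
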